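**Strategy.** Germacrane numbering is used (ring C1–C10; lactone O on C6, C11 on C7, C12 carbonyl, C13 methylene; C14 formyl, C15 hydroxymethyl). The lactone carbinol C6 is allylic to the ring alkene C4=C5, so the α-methylene-γ-butyrolactone ring (O, C12, C11, C7, C6) is a hidden 1,3-diene: a palladium-catalysed [3+2] heteroannulation of 2-bromoacrylic acid onto an acyclic (Z,E)-diene C7=C6–C5=C4 forges C7–C11 and O–C6 in one operation and sets C6 and C7 from the free C8 hydroxyl of a chiral-pool butenolide. The ten-membered ring is closed afterwards at C9–C10 by an intramolecular Nozaki–Hiyama–Kishi reaction.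

Key step: step 7

Remark: (R)-5-(hydroxymethyl)furan-2(5H)-one 1 is assumed to be purchasable; if not, it is the known product of a (Z)-selective Wittig reaction and acid lactonisation of L-glyceraldehyde acetonide.
Remark: phosphonium salt 4 is assumed to be purchasable; otherwise it comes in one step from 5-bromopent-1-ene and PPh3.

Step 1
Reactants: 1 (R)-5-(hydroxymethyl)furan-2(5H)-one
Product: 2 (R)-5-{[(tert-butyldimethylsilyl)oxy]methyl}furan-2(5H)-one
Conditions: TBSCl, imidazole, CH2Cl2, 0 °C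
Reagents that add atoms: tert-butyldimethylsilyl chloride, CC(C)(C)[Si](C)(C)Cl
Why: Imidazole-mediated silylation of the primary alcohol at low temperature should leave the base-sensitive γ-stereocentre (the future C8) untouched.

Step 2
Reactants: 2 (R)-5-{[(tert-butyldimethylsilyl)oxy]methyl}furan-2(5H)-one
Product: 3 (5R)-5-{[(tert-butyldimethylsilyl)oxy]methyl}-2,5-dihydrofuran-2-ol
Conditions: i-Bu2AlH (1.1 equiv), CH2Cl2, −78 °C; aq. KNaC4H4O6
Reagents that add atoms: none
Why: Low-temperature hydride reduction of a lactone stops at the tetrahedral aluminate and should give the lactol, a ring-locked form of the (Z)-4-hydroxy-2-enal.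

Step 3
Reactants: 4 (pent-4-en-1-yl)triphenylphosphonium bromide; 5 ethyl chloroformate
Product: 8 ethyl 2-(triphenyl-λ5-phosphanylidene)hex-5-enoate, via pent-4-enylidene(triphenyl)phosphorane 6 (not isolated), via (1-ethoxy-1-oxohex-5-en-2-yl)triphenylphosphonium chloride 7 (not isolated)
Conditions: NaN(SiMe3)2 (1.0 equiv), THF, −78 to 0 °C; added to ClCO2Et (1.2 equiv), THF, −78 °C; then aq. NaOH, CH2Cl2, rt
Reagents that add atoms: none
Why: C-acylation of a non-stabilised ylide with a chloroformate, then deprotonation of the α-ester phosphonium salt, is the standard entry to α-alkyl stabilised Wittig reagents.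

Step 4
Reactants: 3 (5R)-5-{[(tert-butyldimethylsilyl)oxy]methyl}-2,5-dihydrofuran-2-ol; 8 ethyl 2-(triphenyl-λ5-phosphanylidene)hex-5-enoate
Product: 9 ethyl (2E,4Z,6R)-2-(but-3-en-1-yl)-7-[(tert-butyldimethylsilyl)oxy]-6-hydroxyhepta-2,4-dienoate
Conditions: toluene, 60 °C
Reagents that add atoms: none
Why: Wittig olefination of the ring-opened hydroxy enal with an α-branched stabilised ylide should be (E)-selective at C4=C5 (ester trans to C6), while the (Z)-geometry of C6=C7 is inherited from the five-membered lactol and the C8 hydroxyl is released free.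

Step 5
Reactants: 9 ethyl (2E,4Z,6R)-2-(but-3-en-1-yl)-7-[(tert-butyldimethylsilyl)oxy]-6-hydroxyhepta-2,4-dienoate
Product: 10 (2E,4Z,6R)-2-(but-3-en-1-yl)-7-[(tert-butyldimethylsilyl)oxy]hepta-2,4-diene-1,6-diol
Conditions: i-Bu2AlH (3.5 equiv), CH2Cl2, −78 °C; aq. KNaC4H4O6
Reagents that add atoms: none
Why: 1,2-Reduction of the conjugated ester to the allylic alcohol C15 by the aluminium hydride should not touch the diene or the silyl ether.

Step 6
Reactants: 10 (2E,4Z,6R)-2-(but-3-en-1-yl)-7-[(tert-butyldimethylsilyl)oxy]hepta-2,4-diene-1,6-diol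
Product: 11 (2R,3Z,5E)-1-[(tert-butyldimethylsilyl)oxy]-6-{[(tert-butyldiphenylsilyl)oxy]methyl}deca-3,5,9-trien-2-ol
Conditions: TBDPSCl (1.05 equiv), imidazole, CH2Cl2, −20 °C
Reagents that add atoms: tert-butyldiphenylsilyl chloride, CC(C)(C)[Si](Cl)(c1ccccc1)c1ccccc1
Why: The bulky silyl chloride should select the primary allylic C15 hydroxyl over the secondary C8 hydroxyl, which must stay free to direct the key step.

Step 7
Reactants: 11 (2R,3Z,5E)-1-[(tert-butyldimethylsilyl)oxy]-6-{[(tert-butyldiphenylsilyl)oxy]methyl}deca-3,5,9-trien-2-ol; 12 2-bromoacrylic acid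
Product: 14 C8-hydroxy α-methylene-γ-butyrolactone, via allylpalladium bromide carboxylate 13 (not isolated)
Conditions: 12 (2 equiv, slow addition), Pd(OAc)2 (10 mol %), PPh3 (20 mol %), n-Bu4NCl (1 equiv), KHCO3 (4 equiv), BHT (cat.), DMF, 60 °C
Reagents that add atoms: none
Why: Larock-type heteroannulation: zerovalent palladium inserts into the C–Br bond of the bromoacrylate, the alkenylpalladium species adds syn across C6=C7 with the alkenyl carbon going to the diene terminus C7 (bond C7–C11) to give the η3-allyl complex over C6–C5–C4 (13), and the pendant carboxylate then attacks C6 (bond O–C6) and releases zerovalent palladium. The closest known reaction type is the palladium-catalysed annulation of 1,3-dienes by aryl or vinylic halides that carry a carboxylic acid. The γ-lactone ring (O, C12, C11, C7, C6) closes by 5-exo attack of the carboxylate oxygen on the allyl terminus C6, the seven-membered alternative at the fully substituted terminus C4 being disfavoured. C7 is controlled by the C8 stereocentre: A(1,3) strain in the (Z)-allylic alcohol holds H8 in the diene plane, and the alkenylpalladium carboxylate should be delivered to the face of the free hydroxyl (hydrogen bond or coordination) and away from the CH2OSi group; C6 is controlled by the (Z)-geometry of C6=C7 together with outer-sphere attack of the carboxylate anti to palladium (chloride and phosphine keep palladium coordinatively saturated), which gives the trans-lactone. The step needs insertion at the disubstituted terminus C7 and not at trisubstituted C4, retention of the C4=C5 geometry (syn/anti exchange would need a tertiary σ-allyl at C4) and trans closure; because the product is an allylic ester that zerovalent palladium can re-ionise, closure is reversible and the trans-lactone is also the thermodynamic sink.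

Step 8
Reactants: 14 C8-hydroxy α-methylene-γ-butyrolactone
Product: 15 C8 methacrylate
Conditions: methacrylic anhydride, Et3N, DMAP (cat.), CH2Cl2, 0 °C to rt
Reagents that add atoms: methacrylic anhydride, C=C(C)C(=O)OC(=O)C(C)=C
Why: DMAP-catalysed acyl transfer to the only free hydroxyl installs the C8 ester with retention of configuration.

Step 9
Reactants: 15 C8 methacrylate; 16 (E)-but-2-enal (crotonaldehyde)
Product: 17 (E)-enal
Conditions: 16 (8 equiv), second-generation Hoveyda–Grubbs catalyst (5 mol %), CH2Cl2, 40 °C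
Reagents that add atoms: none
Why: Olefin cross-metathesis of the terminal alkene with excess crotonaldehyde should give the (E)-enal C1=C10–C14, because the electron-poor 1,1-disubstituted alkenes and the trisubstituted C4=C5 alkene are much slower partners.

Step 10
Reactants: 17 (E)-enal
Product: 18 (Z)-2-iodoenal
Conditions: I2 (2 equiv), K2CO3 (1.2 equiv), DMAP (0.2 equiv), THF/H2O (1:1), rt
Reagents that add atoms: iodine, II
Why: Amine-catalysed α-iodination of an enal (conjugate addition of DMAP, iodination of the enolate, elimination; a Morita–Baylis–Hillman-type halogenation) should give the (Z)-2-iodoenal with iodine cis to C2, the geometry the ring alkene needs.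

Step 11
Reactants: 18 (Z)-2-iodoenal
Product: 20 C9 alcohol dimethyl acetal, via silyl ether dimethyl acetal 19 (not isolated)
Conditions: HC(OMe)3 (5 equiv), CSA (10 mol %), MeOH, 0 °C to rt; NaHCO3 quench
Reagents that add atoms: trimethyl orthoformate, COC(OC)OC; methanol, CO
Why: Acid-catalysed acetalisation masks the C14 aldehyde for the chromium step, and the same acidic methanol should cleave the primary tert-butyldimethylsilyl ether at C9 while the more robust tert-butyldiphenylsilyl ether at C15 stays.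

Step 12
Reactants: 20 C9 alcohol dimethyl acetal
Product: 21 C9 aldehyde
Conditions: Dess–Martin periodinane, NaHCO3, CH2Cl2, 0 °C to rt
Reagents that add atoms: none
Why: Buffered Dess–Martin oxidation should give the α-acyloxy aldehyde without epimerisation at C8 or acyl migration.

Step 13
Reactants: 21 C9 aldehyde
Product: 22 macrocyclic C9 alcohol
Conditions: CrCl2 (10 equiv), NiCl2 (0.1 equiv), DMSO/THF (3:1), 0.003 M, rt
Reagents that add atoms: none
Why: Intramolecular Nozaki–Hiyama–Kishi reaction, in which the nickel-catalysed alkenylchromium species keeps the alkene geometry and adds to the aldehyde at high dilution; Felkin–Anh (non-chelated) attack anti to the C8 acyloxy group should give the 8,9-anti (9S) alcohol.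

Step 14
Reactants: 22 macrocyclic C9 alcohol
Product: 23 C9 acetate
Conditions: Ac2O, pyridine, DMAP (cat.), CH2Cl2, 0 °C
Reagents that add atoms: acetic anhydride, CC(=O)OC(C)=O
Why: Standard DMAP-catalysed acetylation of the secondary allylic alcohol proceeds with retention at C9.

Step 15
Reactants: 23 C9 acetate
Product: 24 CNP0147326.13 (target)
Conditions: aq. HF (48 %), MeCN, 0 °C to rt
Reagents that add atoms: water, O
Why: Aqueous HF should hydrolyse the dimethyl acetal to the C14 enal and cleave the C15 silyl ether in one operation, since the esters and the lactone tolerate these acidic conditions.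

**Compound list**

1 | (R)-5-(hydroxymethyl)furan-2(5H)-one | OC[C@@H]1OC(=O)C=C1 | starting material
2 | (R)-5-{[(tert-butyldimethylsilyl)oxy]methyl}furan-2(5H)-one | CC(C)(C)[Si](C)(C)OC[C@@H]1OC(=O)C=C1 | intermediate
3 | (5R)-5-{[(tert-butyldimethylsilyl)oxy]methyl}-2,5-dihydrofuran-2-ol (lactol, both anomers) | CC(C)(C)[Si](C)(C)OC[C@@H]1OC(O)C=C1 | intermediate
4 | (pent-4-en-1-yl)triphenylphosphonium bromide | C=CCCC[P+](c1ccccc1)(c1ccccc1)c1ccccc1.[Br-] | starting material
5 | ethyl chloroformate | CCOC(=O)Cl | starting material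
6 | pent-4-enylidene(triphenyl)phosphorane | C=CCCC=P(c1ccccc1)(c1ccccc1)c1ccccc1 | intermediate
7 | (1-ethoxy-1-oxohex-5-en-2-yl)triphenylphosphonium chloride | CCOC(=O)C(CCC=C)[P+](c1ccccc1)(c1ccccc1)c1ccccc1.[Cl-] | intermediate
8 | ethyl 2-(triphenyl-λ5-phosphanylidene)hex-5-enoate | CCOC(=O)C(CCC=C)=P(c1ccccc1)(c1ccccc1)c1ccccc1 | intermediate
9 | ethyl (2E,4Z,6R)-2-(but-3-en-1-yl)-7-[(tert-butyldimethylsilyl)oxy]-6-hydroxyhepta-2,4-dienoate | CC(C)(C)[Si](C)(C)OC[C@H](O)/C=C\C=C(\C(=O)OCC)CCC=C | intermediate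
10 | (2E,4Z,6R)-2-(but-3-en-1-yl)-7-[(tert-butyldimethylsilyl)oxy]hepta-2,4-diene-1,6-diol | CC(C)(C)[Si](C)(C)OC[C@H](O)/C=C\C=C(\CO)CCC=C | intermediate
11 | (2R,3Z,5E)-1-[(tert-butyldimethylsilyl)oxy]-6-{[(tert-butyldiphenylsilyl)oxy]methyl}deca-3,5,9-trien-2-ol | CC(C)(C)[Si](C)(C)OC[C@H](O)/C=C\C=C(\CO[Si](c1ccccc1)(c1ccccc1)C(C)(C)C)CCC=C | intermediate
12 | 2-bromoprop-2-enoic acid (2-bromoacrylic acid) | C=C(Br)C(=O)O | starting material
13 | allylpalladium bromide carboxylate (σ-allyl form of the η3-allyl complex; 1-carboxylatovinyl on C7 and palladium on C6, added syn; potassium salt, phosphine ligands omitted) | CC(C)(C)[Si](C)(C)OC[C@H](O)[C@@H](C(=C)C(=O)[O-])[C@@H]([Pd]Br)/C=C(/CO[Si](c1ccccc1)(c1ccccc1)C(C)(C)C)CCC=C.[K+] | intermediate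
14 | (4R,5R)-4-[(1R)-2-[(tert-butyldimethylsilyl)oxy]-1-hydroxyethyl]-5-[(1E)-2-{[(tert-butyldiphenylsilyl)oxy]methyl}hexa-1,5-dien-1-yl]-3-methylideneoxolan-2-one | CC(C)(C)[Si](C)(C)OC[C@H](O)[C@H]1C(=C)C(=O)O[C@@H]1/C=C(/CO[Si](c1ccccc1)(c1ccccc1)C(C)(C)C)CCC=C | intermediate
15 | (1R)-2-[(tert-butyldimethylsilyl)oxy]-1-[(2R,3S)-2-[(1E)-2-{[(tert-butyldiphenylsilyl)oxy]methyl}hexa-1,5-dien-1-yl]-4-methylidene-5-oxooxolan-3-yl]ethyl 2-methylprop-2-enoate | CC(C)(C)[Si](C)(C)OC[C@H](OC(=O)C(C)=C)[C@H]1C(=C)C(=O)O[C@@H]1/C=C(/CO[Si](c1ccccc1)(c1ccccc1)C(C)(C)C)CCC=C | intermediate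
16 | (E)-but-2-enal (crotonaldehyde) | C/C=C/C=O | starting material
17 | (1R)-2-[(tert-butyldimethylsilyl)oxy]-1-[(2R,3S)-2-[(1E,5E)-2-{[(tert-butyldiphenylsilyl)oxy]methyl}-7-oxohepta-1,5-dien-1-yl]-4-methylidene-5-oxooxolan-3-yl]ethyl 2-methylprop-2-enoate | CC(C)(C)[Si](C)(C)OC[C@H](OC(=O)C(C)=C)[C@H]1C(=C)C(=O)O[C@@H]1/C=C(/CO[Si](c1ccccc1)(c1ccccc1)C(C)(C)C)CC/C=C/C=O | intermediate
18 | (1R)-2-[(tert-butyldimethylsilyl)oxy]-1-[(2R,3S)-2-[(1E,5Z)-2-{[(tert-butyldiphenylsilyl)oxy]methyl}-6-iodo-7-oxohepta-1,5-dien-1-yl]-4-methylidene-5-oxooxolan-3-yl]ethyl 2-methylprop-2-enoate | CC(C)(C)[Si](C)(C)OC[C@H](OC(=O)C(C)=C)[C@H]1C(=C)C(=O)O[C@@H]1/C=C(/CO[Si](c1ccccc1)(c1ccccc1)C(C)(C)C)CC/C=C(/C=O)I | intermediate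
19 | (1R)-2-[(tert-butyldimethylsilyl)oxy]-1-[(2R,3S)-2-[(1E,5Z)-2-{[(tert-butyldiphenylsilyl)oxy]methyl}-6-iodo-7,7-dimethoxyhepta-1,5-dien-1-yl]-4-methylidene-5-oxooxolan-3-yl]ethyl 2-methylprop-2-enoate | CC(C)(C)[Si](C)(C)OC[C@H](OC(=O)C(C)=C)[C@H]1C(=C)C(=O)O[C@@H]1/C=C(/CO[Si](c1ccccc1)(c1ccccc1)C(C)(C)C)CC/C=C(/C(OC)OC)I | intermediate
20 | (1R)-1-[(2R,3S)-2-[(1E,5Z)-2-{[(tert-butyldiphenylsilyl)oxy]methyl}-6-iodo-7,7-dimethoxyhepta-1,5-dien-1-yl]-4-methylidene-5-oxooxolan-3-yl]-2-hydroxyethyl 2-methylprop-2-enoate | OC[C@H](OC(=O)C(C)=C)[C@H]1C(=C)C(=O)O[C@@H]1/C=C(/CO[Si](c1ccccc1)(c1ccccc1)C(C)(C)C)CC/C=C(/C(OC)OC)I | intermediate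
21 | (1R)-1-[(2R,3S)-2-[(1E,5Z)-2-{[(tert-butyldiphenylsilyl)oxy]methyl}-6-iodo-7,7-dimethoxyhepta-1,5-dien-1-yl]-4-methylidene-5-oxooxolan-3-yl]-2-oxoethyl 2-methylprop-2-enoate | O=C[C@H](OC(=O)C(C)=C)[C@H]1C(=C)C(=O)O[C@@H]1/C=C(/CO[Si](c1ccccc1)(c1ccccc1)C(C)(C)C)CC/C=C(/C(OC)OC)I | intermediate
22 | (6R,7S,8R,9S)-15-[(tert-butyldiphenylsilyl)oxy]-9-hydroxy-14,14-dimethoxy-8-(methacryloyloxy)germacra-1(10)E,4E,11(13)-trien-12,6-olide (both ring alkenes cis within the ring) | C=C(C)C(=O)O[C@@H]1[C@H]2C(=C)C(=O)O[C@@H]2/C=C(/CO[Si](c3ccccc3)(c3ccccc3)C(C)(C)C)CC/C=C(/C(OC)OC)[C@@H]1O | intermediate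
23 | (6R,7S,8R,9S)-9-acetoxy-15-[(tert-butyldiphenylsilyl)oxy]-14,14-dimethoxy-8-(methacryloyloxy)germacra-1(10)E,4E,11(13)-trien-12,6-olide | C=C(C)C(=O)O[C@@H]1[C@H]2C(=C)C(=O)O[C@@H]2/C=C(/CO[Si](c3ccccc3)(c3ccccc3)C(C)(C)C)CC/C=C(/C(OC)OC)[C@@H]1OC(C)=O | intermediate
24 | CNP0147326.13: (6R,7S,8R,9S)-9-acetoxy-15-hydroxy-8-(methacryloyloxy)-14-oxogermacra-1(10)E,4E,11(13)-trien-12,6-olide | C=C(C)C(=O)O[C@@H]1[C@H]2C(=C)C(=O)O[C@@H]2/C=C(/CO)CC/C=C(/C=O)[C@@H]1OC(C)=O | target

**Step count and risks**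

Total step count: 15. Longest linear sequence: 14 steps (steps 1, 2 and 4 to 15, from 1); step 3 is the side branch.

Steps most likely to fail:

Step 7 (key step). Insertion of the internal (Z)-diene into the alkenylpalladium bond may be slow, so that the bromoacrylate polymerises or the allylpalladium intermediate loses a β-hydrogen to give a triene. Delivery may also occur to the other face of C7, or the C–O bond may form on the palladium-bearing face (cis-lactone). The free C8 hydroxyl may translactonise onto C12 under base. The fallback sets out from 11 and comes back at 14. Oxidative radical annulation with malonic acid, Mn(OAc)3 dihydrate (trivalent manganese) and catalytic Cu(OAc)2 in AcOH at 50 °C should add the malonyl radical to C7, oxidise the allyl radical to the cation and close it at C6 to the trans-lactone, giving the 11-carboxy lactone F1. Decarboxylative Mannich methylenation of F1 (aq. formaldehyde, Et2NH, NaOAc, AcOH, 70 °C) then gives 14.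

Step 13. Oligomerisation may compete with ring closure, facial selectivity at C9 may be low in the strained macrocyclic transition state, and the methacryloyl group may migrate from O8 to the new chromium alkoxide at O9. The fallback sets out from 15 and comes back at 23; it moves the ring closure to C1=C10 and sets C9 in an open chain. CSA in MeOH removes the tert-butyldimethylsilyl group to give the C9 alcohol F2. Dess–Martin oxidation gives the aldehyde F3. Intermolecular Nozaki–Hiyama–Kishi addition of 2-bromo-3,3-dimethoxyprop-1-ene (CrCl2, catalytic NiCl2, DMF) under Felkin–Anh control gives the allylic alcohol F4. Acetylation (Ac2O, pyridine, DMAP) gives the acetate F5. Ring-closing metathesis between the C1 vinyl group and the C10 methylidene (second-generation Hoveyda–Grubbs catalyst, toluene, 80 °C, high dilution) then gives 23.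

Step 9. Ring-closing metathesis of the terminal alkene onto the exocyclic methylene C13 (eight-membered ring) or sequestration of the catalyst may compete with cross-metathesis. The fallback sets out from 15 and comes back at 17; it masks the exocyclic methylene temporarily. Conjugate addition of Me2NH (1 equiv, THF, 0 °C) to the α-methylene lactone gives the Mannich base F6. Cross-metathesis of its camphorsulfonate salt with crotonaldehyde (second-generation Hoveyda–Grubbs catalyst, CH2Cl2, 40 °C) gives the enal F7. Quaternisation with MeI and elimination with NaHCO3 restores the methylene and gives 17.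

Further compounds
F1 | step 7 | 11-carboxy lactone: (4R,5R)-4-[(1R)-2-[(tert-butyldimethylsilyl)oxy]-1-hydroxyethyl]-5-[(1E)-2-{[(tert-butyldiphenylsilyl)oxy]methyl}hexa-1,5-dien-1-yl]-2-oxooxolane-3-carboxylic acid (C11 epimers) | CC(C)(C)[Si](C)(C)OC[C@H](O)[C@H]1C(C(=O)O)C(=O)O[C@@H]1/C=C(/CO[Si](c1ccccc1)(c1ccccc1)C(C)(C)C)CCC=C
F2 | step 13 | C9 alcohol: (1R)-1-[(2R,3S)-2-[(1E)-2-{[(tert-butyldiphenylsilyl)oxy]methyl}hexa-1,5-dien-1-yl]-4-methylidene-5-oxooxolan-3-yl]-2-hydroxyethyl 2-methylprop-2-enoate | OC[C@H](OC(=O)C(C)=C)[C@H]1C(=C)C(=O)O[C@@H]1/C=C(/CO[Si](c1ccccc1)(c1ccccc1)C(C)(C)C)CCC=C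
F3 | step 13 | C9 aldehyde: (1R)-1-[(2R,3S)-2-[(1E)-2-{[(tert-butyldiphenylsilyl)oxy]methyl}hexa-1,5-dien-1-yl]-4-methylidene-5-oxooxolan-3-yl]-2-oxoethyl 2-methylprop-2-enoate | O=C[C@H](OC(=O)C(C)=C)[C@H]1C(=C)C(=O)O[C@@H]1/C=C(/CO[Si](c1ccccc1)(c1ccccc1)C(C)(C)C)CCC=C
F4 | step 13 | open-chain (8R,9S) allylic alcohol: (1R,2S)-1-[(2R,3S)-2-[(1E)-2-{[(tert-butyldiphenylsilyl)oxy]methyl}hexa-1,5-dien-1-yl]-4-methylidene-5-oxooxolan-3-yl]-2-hydroxy-3-(dimethoxymethyl)but-3-en-1-yl 2-methylprop-2-enoate | C=C(C(OC)OC)[C@H](O)[C@H](OC(=O)C(C)=C)[C@H]1C(=C)C(=O)O[C@@H]1/C=C(/CO[Si](c1ccccc1)(c1ccccc1)C(C)(C)C)CCC=C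
F5 | step 13 | 9-acetate of F4 | C=C(C(OC)OC)[C@H](OC(C)=O)[C@H](OC(=O)C(C)=C)[C@H]1C(=C)C(=O)O[C@@H]1/C=C(/CO[Si](c1ccccc1)(c1ccccc1)C(C)(C)C)CCC=C
F6 | step 9 | dimethylamine adduct of 15 at C13 (4-[(dimethylamino)methyl] lactone, C11 epimers) | CC(C)(C)[Si](C)(C)OC[C@H](OC(=O)C(C)=C)[C@H]1C(CN(C)C)C(=O)O[C@@H]1/C=C(/CO[Si](c1ccccc1)(c1ccccc1)C(C)(C)C)CCC=C
F7 | step 9 | (E)-enal from cross-metathesis of F6 (dimethylamine adduct of 17) | CC(C)(C)[Si](C)(C)OC[C@H](OC(=O)C(C)=C)[C@H]1C(CN(C)C)C(=O)O[C@@H]1/C=C(/CO[Si](c1ccccc1)(c1ccccc1)C(C)(C)C)CC/C=C/C=O
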